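Taken by itself, the pairing of E would bring E from 10 mM to 2.94 mM in 3.0 s, a reacted part of 70.6%, which is less than the 80% wanted.

    E + Q → D + X (k1 = 24 M⁻¹ s⁻¹)
    Q + D ⇌ Q.D, settled at all times (K2 = 1000 M⁻¹)
    Q + D ⇌ J, settled at all times (K3 = 42 M⁻¹)
    2 E → E2 (k4 = 40 M⁻¹ s⁻¹)

E 10 mM; time 3.0 s

- the concentration of Q at which the part of the E that has reacted at 3.0 s is just 80%, in mM

- a species is counted by the E in it: one E2 counts as two
- amounts and yields of D count J too
- for a step with 2 of a species take k times the square, and two of it per event
- the amount of Q is what is sought; it is there from the start
- run time (flask): 3.0 s

So Q supplies a correction, and the correction is what is reckoned here. How large must it be? The reciprocal of [E] suits the question, because the pairing raises it at a steady 80.0 M⁻¹ s⁻¹. Call r the rate at which the turning of E + Q uses E over the rate at which the pairing uses it; the reciprocal then climbs at the pairing's rate plus r times that rate. The target [E] of 2.00 mM therefore sets the required mean ratio, the extra rise of the reciprocal over the rise the pairing gives, as a time mean of r of 0.667.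

What free Q does that take? Since r is 0.300 times [Q]/[E], and the reciprocal of [E], taken as a straight climb, has a mean of 300 M⁻¹, free Q must average near 7.41 mM as an estimate.

Must the charge be larger? Yes: at that Q, bound D stands to free D as 7.72 to one, so 88.5% of the D released takes a second Q, and the charge lies above 7.41 mM by what has been spent. This reckoning stops there, without a figure for the charge.

The forecast gives 11.6 mM, on the ground that “nearly all the D released ties up a second Q”.

The simulation gives 11.7 mM of Q, which agrees with the forecast within its tolerance. In this flask r reads 0.51 at 0.752 s, below the required mean, and then stands above that mean and about level with the pairing, at 0.99 at 3.00 s.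

(All constants were chosen freely; the result is computed.)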